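The biaryl bond is made last, by Suzuki coupling of two chromene halves. The pyran of the prenylated half (ring A: O1, C2, C3, C4, C4a, C8a) is first closed one atom too large, as a 3-methyl-2,5-dihydro-1-benzoxepine, by ring-closing metathesis of a symmetric 2,6-diprenylphenyl methallyl ether. Base then contracts it in one operation: 1,4-elimination cleaves O1–CH2, the ring-enforced Z-dienylphenol undergoes a [1,7]-H shift, and oxa-6π closure bonds O1 to the methyl-bearing carbon. The step exploits the O1–C2(CH3)2–C3=C4 unit of ring A: one geminal methyl is the expelled ring CH2, and C3=C4 inherits the cis geometry stored in the oxepine.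

Key step: step 4

Remark: the target has no stereocentre, so only olefin geometry needs control; 5-bromo-2,3-dihydroxybenzaldehyde is assumed to be purchasable.

Step 1
Reactants: 1 4-bromophenol; 2 prenyl bromide (1-bromo-3-methylbut-2-ene)
Product: 3 4-bromo-2,6-bis(3-methylbut-2-en-1-yl)phenol
Conditions: 2 (2.3 equiv), KOH (2.5 equiv), H2O, rt, vigorous stirring
Reagents that add atoms: prenyl bromide (2), CC(C)=CCBr
Why: In water the phenoxide oxygen is masked by hydrogen bonding, so the ambident anion should be alkylated by the soft allylic bromide at both free ortho carbons (ortho-C-alkylation of a phenoxide), the para position being blocked by bromine.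

Step 2
Reactants: 3 4-bromo-2,6-bis(3-methylbut-2-en-1-yl)phenol; 4 methallyl bromide (3-bromo-2-methylprop-1-ene)
Product: 5 5-bromo-1,3-bis(3-methylbut-2-en-1-yl)-2-[(2-methylprop-2-en-1-yl)oxy]benzene
Conditions: 4 (1.3 equiv), K2CO3 (2 equiv), acetone, reflux
Reagents that add atoms: methallyl bromide (4), CC(=C)CBr
Why: Williamson ether synthesis: in a polar aprotic solvent the potassium phenoxide should react at oxygen with the primary allylic bromide, and no free ortho or para carbon is left for C-alkylation.

Step 3
Reactants: 5 5-bromo-1,3-bis(3-methylbut-2-en-1-yl)-2-[(2-methylprop-2-en-1-yl)oxy]benzene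
Product: 6 7-bromo-3-methyl-9-(3-methylbut-2-en-1-yl)-2,5-dihydro-1-benzoxepine
Conditions: second-generation Hoveyda–Grubbs catalyst (5 mol%), toluene (0.01 M), 80 °C, argon sparge
Reagents that add atoms: none
Why: Ring-closing metathesis: the ruthenium alkylidene should load onto one of the two equivalent prenyl groups and close on the methallyl olefin to the seven-membered cis-trisubstituted cycloalkene, driven by escape of gaseous isobutene, while the second prenyl group has no partner within reach.

Step 4
Reactants: 6 7-bromo-3-methyl-9-(3-methylbut-2-en-1-yl)-2,5-dihydro-1-benzoxepine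
Product: 9 6-bromo-2,2-dimethyl-8-(3-methylbut-2-en-1-yl)-2H-chromene, via Z-dienylphenol 7 (not isolated), via o-quinone methide 8 (not isolated)
Conditions: LiN(iPr)2 (1.15 equiv, commercial solution), THF, −78 to 0 °C; AcOH (1.3 equiv); then reflux
Reagents that add atoms: none
Why: LiN(iPr)2 removes the doubly activated (benzylic and allylic) C5–H of 6, and the ring-bound allyl anion expels the aryloxide from C2 (vinylogous E1cB, 1,4-elimination), which opens the oxepine to the lithium phenolate of 7. Because C5a and C3 are held cis across C4–C5 by the seven-membered ring, the new styrenyl double bond is born Z, the only geometry from which, after the AcOH quench, the phenolic O–H can reach the diene terminus in an antarafacial [1,7]-H shift to give o-quinone methide 8. Compound 8 closes by thermal disrotatory oxa-6π electrocyclisation (O1 to the dimethyl-substituted terminus), which rearomatises ring A and delivers the six-membered pyran, the former ring CH2 ending as a geminal methyl group. The closest known reaction types are the base-induced ring opening of 5,6-dihydro-2H-pyrans to Z-dienols and the thermal cyclisation of Z-configured o-butadienylphenols to 2H-chromenes. No stereocentre is formed. The step needs ring deprotonation to win over the equally acidic prenyl CH2: only the ring anion carries a leaving group, so it drains irreversibly to the weakly basic phenolate while the prenyl anion is returned through HN(iPr)2, and a slight excess of base at low temperature spares the aryl bromide.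

Step 5
Reactants: 10 5-bromo-2,3-dihydroxybenzaldehyde; 11 2-methylprop-1-en-1-ylmagnesium bromide
Product: 14 6-bromo-2,2-dimethyl-2H-chromen-8-ol, via allylic alcohol 12 (not isolated), via o-quinone methide 13 (not isolated)
Conditions: 11 (3.5 equiv), THF, 0 °C to rt; 1 M HCl, 0 °C; then toluene, 90 °C, under N2
Reagents that add atoms: 2-methylprop-1-en-1-ylmagnesium bromide (11), CC(C)=C[Mg]Br
Why: Grignard 1,2-addition to the aldehyde (two equivalents are spent on the phenolic OH groups) should give racemic 12, which loses water on heating through o-quinone methide 13 and closes by oxa-6π electrocyclisation; only the OH ortho to the carbinol can form the quinone methide, so the other one stays free as the 8-OH.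

Step 6
Reactants: 14 6-bromo-2,2-dimethyl-2H-chromen-8-ol; 15 bis(pinacolato)diboron
Product: 16 2,2-dimethyl-6-(4,4,5,5-tetramethyl-1,3,2-dioxaborolan-2-yl)-2H-chromen-8-ol
Conditions: 15 (1.2 equiv), Pd(dppf)Cl2 (3 mol%), KOAc (3 equiv), 1,4-dioxane, 90 °C
Reagents that add atoms: bis(pinacolato)diboron (15), CC1(C)OB(OC1(C)C)B1OC(C)(C)C(C)(C)O1
Why: Miyaura borylation (oxidative addition of the aryl bromide to zerovalent palladium, acetate-assisted transmetalation, reductive elimination) uses a base mild enough to tolerate the free phenol and the chromene olefin.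

Step 7
Reactants: 9 6-bromo-2,2-dimethyl-8-(3-methylbut-2-en-1-yl)-2H-chromene; 16 2,2-dimethyl-6-(4,4,5,5-tetramethyl-1,3,2-dioxaborolan-2-yl)-2H-chromen-8-ol
Product: 17 2,2-dimethyl-6-[2,2-dimethyl-8-(3-methylbut-2-en-1-yl)-2H-chromen-6-yl]-2H-chromen-8-ol (target)
Conditions: Pd(dppf)Cl2 (3 mol%), K2CO3 (3 equiv), 1,4-dioxane/H2O, 85 °C
Reagents that add atoms: none
Why: Suzuki–Miyaura cross-coupling should join C6 of ring A to C6 of ring B, since both chromene ethers, the prenyl olefin and the phenol (carried as its phenoxide) are inert to aqueous carbonate.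

Compound list
1 | 4-bromophenol | Oc1ccc(Br)cc1 | starting material
2 | prenyl bromide (1-bromo-3-methylbut-2-ene) | CC(C)=CCBr | starting material
3 | 4-bromo-2,6-bis(3-methylbut-2-en-1-yl)phenol | CC(C)=CCc1cc(Br)cc(CC=C(C)C)c1O | intermediate
4 | methallyl bromide (3-bromo-2-methylprop-1-ene) | CC(=C)CBr | starting material
5 | 5-bromo-1,3-bis(3-methylbut-2-en-1-yl)-2-[(2-methylprop-2-en-1-yl)oxy]benzene | CC(=C)COc1c(CC=C(C)C)cc(Br)cc1CC=C(C)C | intermediate
6 | 7-bromo-3-methyl-9-(3-methylbut-2-en-1-yl)-2,5-dihydro-1-benzoxepine | CC1=CCc2cc(Br)cc(CC=C(C)C)c2OC1 | intermediate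
7 | 4-bromo-2-[(1Z)-3-methylbuta-1,3-dien-1-yl]-6-(3-methylbut-2-en-1-yl)phenol (lithium salt until the quench) | CC(=C)/C=C\c1cc(Br)cc(CC=C(C)C)c1O | intermediate
8 | (6Z)-4-bromo-6-(3-methylbut-2-en-1-ylidene)-2-(3-methylbut-2-en-1-yl)cyclohexa-2,4-dien-1-one | CC(C)=C/C=C1/C=C(Br)C=C(CC=C(C)C)C1=O | intermediate
9 | 6-bromo-2,2-dimethyl-8-(3-methylbut-2-en-1-yl)-2H-chromene | CC(C)=CCc1cc(Br)cc2c1OC(C)(C)C=C2 | intermediate
10 | 5-bromo-2,3-dihydroxybenzaldehyde | O=Cc1cc(Br)cc(O)c1O | starting material
11 | 2-methylprop-1-en-1-ylmagnesium bromide | CC(C)=C[Mg]Br | starting material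
12 | 5-bromo-3-(1-hydroxy-3-methylbut-2-en-1-yl)benzene-1,2-diol (racemic) | CC(C)=CC(O)c1cc(Br)cc(O)c1O | intermediate
13 | (6Z)-4-bromo-2-hydroxy-6-(3-methylbut-2-en-1-ylidene)cyclohexa-2,4-dien-1-one | CC(C)=C/C=C1/C=C(Br)C=C(O)C1=O | intermediate
14 | 6-bromo-2,2-dimethyl-2H-chromen-8-ol | CC1(C)C=Cc2cc(Br)cc(O)c2O1 | intermediate
15 | bis(pinacolato)diboron | CC1(C)OB(OC1(C)C)B1OC(C)(C)C(C)(C)O1 | starting material
16 | 2,2-dimethyl-6-(4,4,5,5-tetramethyl-1,3,2-dioxaborolan-2-yl)-2H-chromen-8-ol | CC1(C)C=Cc2cc(cc(O)c2O1)B1OC(C)(C)C(C)(C)O1 | intermediate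
17 | 2,2-dimethyl-6-[2,2-dimethyl-8-(3-methylbut-2-en-1-yl)-2H-chromen-6-yl]-2H-chromen-8-ol | CC(C)=CCc1cc(-c2cc(O)c3c(c2)C=CC(C)(C)O3)cc2c1OC(C)(C)C=C2 | target

Total step count: 7. Longest linear sequence: 5 (steps 1, 2, 3, 4, 7).

Steps most likely to fail

1. Step 4.
- **Risk:** Deprotonation may occur at the equally acidic prenyl CH2, with migration of that double bond into conjugation. Deprotonation next to the ring oxygen and attack of the amide base on the aryl bromide are also possible.
- **Fallback:** π-Allylpalladium chemistry replaces carbanion chemistry and is used only after the bromide is gone. It sets out from 6, which is coupled with 16 under the conditions of step 7 to give 2,2-dimethyl-6-[3-methyl-9-(3-methylbut-2-en-1-yl)-2,5-dihydro-1-benzoxepin-7-yl]-2H-chromen-8-ol F1. Catalytic Pd(OAc)2/PPh3 in refluxing dioxane then ionises the primary allylic aryl ether. β-Hydride elimination from the π-allyl complex (palladium-catalysed 1,4-elimination of allylic aryl ethers) opens the oxepine to 6-[4-hydroxy-3-(3-methylbuta-1,3-dien-1-yl)-5-(3-methylbut-2-en-1-yl)phenyl]-2,2-dimethyl-2H-chromen-8-ol F2 as an E/Z mixture. Catalytic pyridinium p-toluenesulfonate protonates the diene terminus to a delocalised allyl/benzyl cation. In that cation the olefin geometry no longer matters, and O1 closes on the tertiary end. The oxepine is still contracted to the pyran, and the fallback comes back to the route at 17.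

2. Step 3.
- **Risk:** Initiation may be slow because neither olefin is monosubstituted. Catalyst decay to ruthenium hydrides could cause olefin migration, and intermolecular cross metathesis could compete.
- **Fallback:** A monosubstituted allyl group serves as the loading site. It sets out from 1:
  - Monoprenylation with one equivalent of 2 (KOH, H2O) gives 4-bromo-2-(3-methylbut-2-en-1-yl)phenol F3.
  - O-Allylation (allyl bromide, K2CO3, acetone) gives 1-(allyloxy)-4-bromo-2-(3-methylbut-2-en-1-yl)benzene F4.
  - Aromatic Claisen rearrangement (N,N-diethylaniline, 190 °C) moves the allyl group to the only free ortho carbon and gives 2-allyl-4-bromo-6-(3-methylbut-2-en-1-yl)phenol F5.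
  - Etherification with 4 as in step 2 gives 1-allyl-5-bromo-3-(3-methylbut-2-en-1-yl)-2-[(2-methylprop-2-en-1-yl)oxy]benzene F6.
  - In F6 the catalyst loads rapidly on the allyl group and closes on the methallyl olefin with loss of ethylene. The fallback comes back to the route at 6.

3. Step 5.
- **Risk:** The magnesium catecholate may precipitate before the aldehyde is consumed, and the unprotected catechol may be oxidised by air during work-up.
- **Fallback:** A Petasis borono-Mannich reaction replaces the organomagnesium addition. It sets out from 10, which is heated with (2-methylprop-1-en-1-yl)boronic acid and dibenzylamine in dioxane. The iminium ion is alkenylated within the phenoxy-boronate complex to give 5-bromo-3-[1-(dibenzylamino)-3-methylbut-2-en-1-yl]benzene-1,2-diol F7. At 90 °C F7 expels the amine to the same o-quinone methide 13 and closes, so the fallback comes back to the route at 14.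

Further compounds
F1 | step 4 | 2,2-dimethyl-6-[3-methyl-9-(3-methylbut-2-en-1-yl)-2,5-dihydro-1-benzoxepin-7-yl]-2H-chromen-8-ol | CC1=CCc2cc(cc(CC=C(C)C)c2OC1)-c1cc(O)c2OC(C)(C)C=Cc2c1
F2 | step 4 | 6-[4-hydroxy-3-(3-methylbuta-1,3-dien-1-yl)-5-(3-methylbut-2-en-1-yl)phenyl]-2,2-dimethyl-2H-chromen-8-ol (E/Z mixture) | CC(=C)C=Cc1cc(cc(CC=C(C)C)c1O)-c1cc(O)c2OC(C)(C)C=Cc2c1
F3 | step 3 | 4-bromo-2-(3-methylbut-2-en-1-yl)phenol | CC(C)=CCc1cc(Br)ccc1O
F4 | step 3 | 1-(allyloxy)-4-bromo-2-(3-methylbut-2-en-1-yl)benzene | C=CCOc1ccc(Br)cc1CC=C(C)C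
F5 | step 3 | 2-allyl-4-bromo-6-(3-methylbut-2-en-1-yl)phenol | C=CCc1cc(Br)cc(CC=C(C)C)c1O
F6 | step 3 | 1-allyl-5-bromo-3-(3-methylbut-2-en-1-yl)-2-[(2-methylprop-2-en-1-yl)oxy]benzene | CC(=C)COc1c(CC=C)cc(Br)cc1CC=C(C)C
F7 | step 5 | 5-bromo-3-[1-(dibenzylamino)-3-methylbut-2-en-1-yl]benzene-1,2-diol (racemic) | CC(C)=CC(N(Cc1ccccc1)Cc1ccccc1)c1cc(Br)cc(O)c1O
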